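**Remark on the chemistry:** the hydroxymethyl oxygen is carried as a triisopropylsilyl ether, because it must outlast the alkoxide of step 7 and the acid of step 8. For that reason the enoate is built from glycolaldehyde dimer and silylated afterwards.

## Analysis of the target

- The target is a diaryl ether with no stereocentre. The ether oxygen is flanked by ortho substituents on both rings, but a configurationally stable axis is not expected, so nothing stereochemical has to be controlled.
- Ring A is a methyl salicylate: C1 carries the ester, C2 the hydrogen-bonded phenol, C4 a methyl group and C6 the ether oxygen.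
- Ring B carries the ether oxygen at C1, a hydroxymethyl group at C2, a methoxy group at C4 and a prenyl (3-methylbut-2-enyl) ether at C6. Its three oxygens must end up as three different ethers.
- The sensitive parts are:
  - the prenyl aryl ether (ionisation in acid, sigmatropic shift on heating, attack of peracids and selenium electrophiles on the alkene);
  - the electron-rich, oxidisable ring B;
  - the benzylic alcohol;
  - the ester and hydroxymethyl pair, which could close to an eight-membered lactone under forcing base.
- The synthesis is hard for two reasons. The inter-ring C–O bond joins a doubly ortho-substituted, electron-rich ring B to a ring A that is not activated for substitution. The oxygens of both rings must also be told apart without statistical alkylation of the finished skeleton.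
- The plan rests on the 1,3-relationship of the C4 and C6 oxygens of ring B. With C1 and C2 as sp3 carbons, ring B is a cyclohexane-1,3-dione whose ether oxygen sits on a carbon alpha to a ketone.
- In that form the hindered ether bond is a plain phenol alkylation, and C2 is the beta carbon of an unsaturated ester.

## Retrosynthetic reasoning

**Protecting groups (25, 24, 23).** Target 25 comes from 24 by loss of the silyl group, and 24 from 23 by loss of the acetal. No skeletal bond is cut; only the order matters. The acetal of 23 is ortho to the ester and should fall under mild acid while the benzylic oxygen is still silylated. The silyl ether is then removed with buffered fluoride, at a stage where the free salicylate hydroxyl tempers the ester.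

**Ester carbon on ring A (23 to 21).** The bond between C1 of ring A and the ester carbon is cut, leading through aryllithium 22 to bromide 21. The ester is installed this late because the enolates of steps 7 and 9 would attack it. In step 7 the enolate of the aryloxy ketone would acylate an ortho ester and close a benzofuranone. Bromine is inert to all of this. Flanked by two oxygens, it should exchange with lithium faster than anything else in 21 reacts.

**Prenyl ether (21 to 19 and 20).** The O–prenyl bond at C6 of ring B is cut, giving phenol 19 and prenyl bromide 20. The prenyl group is added after the oxidising step 9, which its alkene would not survive. It is added before the carboxylation, so that no free phenol passes through the organolithium step.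

**Aromatisation (19 to 14).** Phenol 19 is traced to enone 14 by returning two hydrogens to C1 and C2 of ring B. C6 becomes a ketone and C4 stays a methyl enol ether. In the forward direction this is a dehydrogenation across C1–C2, and the resulting dienone 18 is one tautomerisation from the arene. The gain is that the ether oxygen at C1 now sits on an sp3 carbon, and the methoxy oxygen is already distinct from the future phenol.

**Enol ether (14 to 13).** The O–methyl bond is cut, leading to dione 13. The forward reaction must put the methyl group on the C4 oxygen. C4 is flanked by two methylene groups, whereas C6 adjoins the aryloxy-bearing carbon, so addition to the C4 carbonyl carbon should be favoured.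

**Ring B (13 to 7 and 11).** Dione 13 is cut at C1–C2 and C4–C5 of ring B.
- These are the two bonds that an unsymmetrical ketone forms in sequence with an unsaturated ester.
- C1 is the acidic aryloxy carbon of ketone 7 and C5 is its methyl group.
- C2 is the beta carbon of enoate 11 and C4 is its ester carbon.
- Any other pair of cuts would put the aryloxy group on the wrong carbon or bring back an ether synthesis on an arene.
- The forward reaction must add through the aryloxy carbon to give adduct 12 and then close through the methyl carbon.

**Ring A fragment (7 back to 1).** Ketone 7 is cut at the O–CH2 bond to phenol 5 and chloroacetone 6. Phenol 5 comes from bis-acetal 4 by loss of one acetal. Bromide 4 comes from 2 through aryllithium 3, and 2 from orcinol 1. Metalation between the two acetal oxygens places bromine on the one carbon that later carries the ester.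

**Enoate (11 back to 8 and 9).** Enoate 11 is cut at the Si–O bond to alcohol 10, and 10 at the C=C bond to glycolaldehyde dimer 8 and ylide 9. The stabilised ylide should give the E geometry.

## Alternatives that were turned down

**Alternative 1:** ring A from a pyrone and an ynol ether.

- **Disconnection:** ring A is cut at C6–C1 and C5–C4.
- **Forward key step:** the ethynyl ether A2 of the ring B phenol A4 adds across C3 and C6 of the silyloxypyrone ester A3. The bridged lactone then loses its bridge by cycloreversion and gives A1, the bis(triisopropylsilyl) ether of the target.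
- **For:** the polarity is matched, since the nucleophilic alkyne terminus meets the electrophilic C6 of the pyrone. Ring A appears fully substituted in one step, with no redox adjustment and no organolithium chemistry.
- **Against:**
  - A4 must be made separately, with its three oxygens already differentiated. That is the hard part of the molecule, and this key step does not address it.
  - A2 has to be made from a hindered phenol by a strong-base elimination. Aryl ynol ethers hydrate and polymerise easily.
  - Pyrone cycloadditions need heat, at which the prenyl aryl ether of A2 can rearrange onto the free ortho carbon.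
  - The silyloxy donor at C4 makes A3 a poorer diene, and its silyl enol ether is labile.
- **Comparison:** this route is more convergent and shorter after the key step. The chosen route instead obtains the oxygen pattern of ring B from the annulation itself, stays near room temperature, and adds the prenyl group only after the harsh steps.

**Alternative 2:** ring B by vinylketene–alkyne benzannulation.

- **Disconnection:** ring B is cut at C2–C3, C3–C4, C5–C6 and C6–C1.
- **Forward key step:** photolysis of diazo enone A6 triggers a Wolff rearrangement to vinylketene A7. A7 adds methoxyacetylene A8 to give a vinylcyclobutenone, which opens and recloses by six-electron electrocyclisation. Tautomerisation gives A5, with the C6 phenol free.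
- **For:** the methoxy and hydroxyl groups are differentiated by the polarity of the cycloaddition. No separate aromatisation is needed, ring A carries its ester throughout, and only prenylation and desilylation remain.
- **Against:**
  - A6 is a beta-aryloxy enone bearing a diazoketone. Making it requires joining the hindered ring A phenol to an enone beta carbon and then a diazo transfer beside a vinylogous ester, which is open to addition–elimination.
  - A8 is volatile and unstable and must be freshly prepared.
  - The aryloxy group sits on the terminus that closes the six-membered ring, which should slow the electrocyclisation.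
  - The photolysis runs in the presence of two aryl ether chromophores.
- **Comparison:** this route is as strong on oxygen differentiation and stronger on step count after the key step. The chosen route offers a precursor reached in four ordinary steps from orcinol 1, thermal enolate chemistry that scales, and a risk confined to the regiochemistry of one enolate.

**Alternative 3:** aryne, ring B phenoxide and carboxylation.

- **Disconnection:** ring A is cut at the C6–O ether bond and the C1–carboxyl bond.
- **Forward key step:** fluoride releases aryne A11 from silyl triflate A10. The potassium salt of A4 adds at the carbon remote from the acetal, and the aryl anion formed next to the acetal is carboxylated in the same flask to give acid A9.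
- **For:** the hindered diaryl ether and the carboxyl carbon are made in one mild step. The regiochemistry follows from the acetal oxygen, and no bromine or organolithium is needed.
- **Against:**
  - The aryl anion is more likely to be protonated than carboxylated.
  - The phenoxide is itself tied up reversibly by the carboxylating gas.
  - The oxygen of A4 is doubly flanked, which lowers its nucleophilicity.
  - The prenyl alkene has allylic hydrogens and is a partner for an ene reaction with A11.
  - A10 and A4 each need several steps, and A4 again carries the unsolved differentiation of the ring B oxygens.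
- **Comparison:** this route is stronger on convergence and on direct formation of the ether bond. The chosen route avoids having to prepare A4 at all, and uses only two-component steps of known behaviour.

Key step: step 7

## Route

Step 1
Reactants: 1 orcinol (5-methylbenzene-1,3-diol)
Product: 2 1,3-bis(methoxymethoxy)-5-methylbenzene
Conditions: NaH, CH3OCH2Cl, DMF, 0 °C → rt
Reagents that add atoms: chloromethyl methyl ether, COCCl
Why: Williamson-type O-alkylation of both phenoxides by a very reactive alpha-chloro ether; the two acetals later direct the metalation of step 2.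

Step 2
Reactants: 2 1,3-bis(methoxymethoxy)-5-methylbenzene
Product: 4 2-bromo-1,3-bis(methoxymethoxy)-5-methylbenzene, via aryllithium 3 (not isolated)
Conditions: n-BuLi, THF, 0 °C; then BrCH2CH2Br, −78 °C → rt
Reagents that add atoms: 1,2-dibromoethane, BrCCBr
Why: Directed ortho-metalation; the position between the two coordinating acetal oxygens is by far the most acidic, and the aryllithium takes bromine from dibromoethane with loss of ethene.

Step 3
Reactants: 4 2-bromo-1,3-bis(methoxymethoxy)-5-methylbenzene
Product: 5 2-bromo-3-(methoxymethoxy)-5-methylphenol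
Conditions: TsOH·H2O (cat.), CH3OH, rt, stopped at partial conversion; recovered 4 resubmitted
Reagents that add atoms: none
Why: Acid-catalysed transacetalisation to methanol removes one acetal; the step is statistical by nature, so it is run to partial conversion and the material balance is closed by recycling 4.

Step 4
Reactants: 5 2-bromo-3-(methoxymethoxy)-5-methylphenol; 6 chloroacetone
Product: 7 1-[2-bromo-3-(methoxymethoxy)-5-methylphenoxy]propan-2-one
Conditions: K2CO3, KI (cat.), acetone, reflux
Reagents that add atoms: none
Why: Williamson ether synthesis on an alpha-halo ketone, a very good SN2 substrate; this places the future diaryl ether oxygen on an sp3 carbon without any hindrance problem.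

Step 5
Reactants: 8 glycolaldehyde dimer (1,4-dioxane-2,5-diol); 9 methyl (triphenylphosphoranylidene)acetate
Product: 10 methyl (E)-4-hydroxybut-2-enoate
Conditions: THF, reflux
Reagents that add atoms: none
Why: Wittig olefination of the monomeric aldehyde in equilibrium with its dimer; the stabilised ylide should give the E alkene.

Step 6
Reactants: 10 methyl (E)-4-hydroxybut-2-enoate
Product: 11 methyl (E)-4-(triisopropylsilyloxy)but-2-enoate
Conditions: i-Pr3SiCl, imidazole, CH2Cl2, 0 °C → rt
Reagents that add atoms: triisopropylsilyl chloride, CC(C)[Si](Cl)(C(C)C)C(C)C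
Why: Standard silylation of a primary alcohol; the bulky silyl group is chosen for stability to alkoxide and to mild acid.

Step 7
Reactants: 7 1-[2-bromo-3-(methoxymethoxy)-5-methylphenoxy]propan-2-one; 11 methyl (E)-4-(triisopropylsilyloxy)but-2-enoate
Product: 13 4-[2-bromo-3-(methoxymethoxy)-5-methylphenoxy]-5-[(triisopropylsilyloxy)methyl]cyclohexane-1,3-dione (racemic, mixture of diastereomers), via Michael adduct 12 (not isolated)
Conditions: KOC(CH3)3 (2.2 equiv), THF, 7 at −20 °C, then 11 added slowly, → rt; then cold 1 M HCl
Reagents that add atoms: none
Why: KOC(CH3)3 deprotonates 7 reversibly, and the enolate on the aryloxy-bearing carbon, the more acidic site, adds to the beta carbon of 11 (bond C1–C2 of ring B); proton transfer then gives the methyl ketone enolate of 12, which attacks the ester carbonyl and expels methoxide (bond C4–C5). The closest known reaction type is the consecutive Michael–Claisen condensation of substituted acetones with alpha,beta-unsaturated esters to 4-substituted cyclohexane-1,3-diones, the logic of the classical dimedone synthesis. The one ring is closed in a 6-exo-trig mode, an enolate carbon attacking a carbonyl group that lies outside the new ring, and the sequence is pulled forward because 13 leaves the equilibria as its stabilised dione enolate. Two stereocentres arise, at the aryloxy carbon and at the silyloxymethyl carbon; neither is controlled, the aryloxy centre remains epimerisable so the trans isomer should prevail, and both are erased in step 9. The selectivity that matters is the site of the Michael addition, since attack through the methyl carbon would lead to a 2-aryloxy dione; it is secured by the inductive effect of the aryloxy oxygen on the enolate equilibrium together with the reversibility of the conjugate addition. Gamma-deprotonation of 11 is limited by forming the ketone enolate first and adding 11 cold, the ketone being much the stronger acid. Ring A offers no acyl group to the enolate because it carries bromine, and the acetal and the silyl ether are inert to alkoxide.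

Step 8
Reactants: 13 4-[2-bromo-3-(methoxymethoxy)-5-methylphenoxy]-5-[(triisopropylsilyloxy)methyl]cyclohexane-1,3-dione
Product: 14 6-[2-bromo-3-(methoxymethoxy)-5-methylphenoxy]-3-methoxy-5-[(triisopropylsilyloxy)methyl]cyclohex-2-en-1-one (racemic, mixture of diastereomers)
Conditions: HC(OCH3)3, CH3OH, pyridinium p-toluenesulfonate (cat.), rt → 40 °C; then Et3N
Reagents that add atoms: trimethyl orthoformate, COC(OC)OC; methanol, CO
Why: Acid-catalysed enol ether formation of a vinylogous acid, in which the alcohol adds to a carbonyl carbon and water is taken up by the orthoformate; the C4 carbonyl lies between two methylene groups, whereas C6 adjoins the aryloxy carbon, so the methoxy group should end up on C4. The conditions equilibrate, so a regioisomer can be resubmitted, and the weak acid should leave the aryl acetal and the silyl ether in place.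

Step 9
Reactants: 14 6-[2-bromo-3-(methoxymethoxy)-5-methylphenoxy]-3-methoxy-5-[(triisopropylsilyloxy)methyl]cyclohex-2-en-1-one
Product: 19 2-[2-bromo-3-(methoxymethoxy)-5-methylphenoxy]-5-methoxy-3-[(triisopropylsilyloxy)methyl]phenol, via lithium dienolate 15 (not isolated), via alpha-selenide 16 (not isolated), via selenoxide 17 (not isolated), via cyclohexadienone 18 (not isolated)
Conditions: LiN(i-Pr)2, THF, −78 °C; PhSeCl, −78 °C; crude selenide: m-CPBA, CH2Cl2, −78 °C; then i-Pr2NH, → rt
Reagents that add atoms: none
Why: Kinetic deprotonation of the vinylogous ester at the alpha-prime carbon (the aryloxy carbon), selenenylation, and selenoxide syn-elimination towards the only beta hydrogen give the cross-conjugated dienone 18, which is the keto tautomer of the phenol and aromatises at once. Selenium should enter anti to the neighbouring silyloxymethyl group, which sets it syn to the hydrogen that has to leave; the amine traps the selenenic acid before it can attack the new phenol.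

Step 10
Reactants: 19 2-[2-bromo-3-(methoxymethoxy)-5-methylphenoxy]-5-methoxy-3-[(triisopropylsilyloxy)methyl]phenol; 20 prenyl bromide (1-bromo-3-methylbut-2-ene)
Product: 21 {[2-(2-bromo-3-(methoxymethoxy)-5-methylphenoxy)-5-methoxy-3-(3-methylbut-2-enyloxy)benzyl]oxy}triisopropylsilane
Conditions: K2CO3, DMF, rt
Reagents that add atoms: none
Why: Williamson O-alkylation of the only free hydroxyl with a reactive allylic bromide under conditions that favour O- over C-alkylation; the prenyl group enters after the oxidising step and is not heated afterwards.

Step 11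
Reactants: 21 {[2-(2-bromo-3-(methoxymethoxy)-5-methylphenoxy)-5-methoxy-3-(3-methylbut-2-enyloxy)benzyl]oxy}triisopropylsilane
Product: 23 methyl 2-(methoxymethoxy)-6-{4-methoxy-2-(3-methylbut-2-enyloxy)-6-[(triisopropylsilyloxy)methyl]phenoxy}-4-methylbenzoate, via aryllithium 22 (not isolated)
Conditions: t-BuLi (2.1 equiv), THF, −78 °C; then ClCO2CH3 (excess), −78 → 0 °C
Reagents that add atoms: methyl chloroformate, COC(=O)Cl
Why: Bromine–lithium exchange at −78 °C is faster than any deprotonation in 21 and gives an aryllithium held between two oxygens; acylation with excess chloroformate gives the ester, whose two ortho substituents slow a second addition.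

Step 12
Reactants: 23 methyl 2-(methoxymethoxy)-6-{4-methoxy-2-(3-methylbut-2-enyloxy)-6-[(triisopropylsilyloxy)methyl]phenoxy}-4-methylbenzoate
Product: 24 methyl 2-hydroxy-6-{4-methoxy-2-(3-methylbut-2-enyloxy)-6-[(triisopropylsilyloxy)methyl]phenoxy}-4-methylbenzoate
Conditions: HCl (about 0.5 M, from a commercial solution in CH3OH), CH3OH/THF, 0 °C → rt, followed closely
Reagents that add atoms: none
Why: Acid-catalysed acetal exchange; an acetal ortho to an ester carbonyl is among the most labile of its kind, which should allow conditions that the prenyl ether tolerates. The benzylic oxygen stays silylated; any silyl ether that is lost here gives 25 directly.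

Step 13
Reactants: 24 methyl 2-hydroxy-6-{4-methoxy-2-(3-methylbut-2-enyloxy)-6-[(triisopropylsilyloxy)methyl]phenoxy}-4-methylbenzoate
Product: 25 methyl 2-hydroxy-6-[2-(hydroxymethyl)-4-methoxy-6-(3-methylbut-2-enyloxy)phenoxy]-4-methylbenzoate (target)
Conditions: (n-Bu)4NF, CH3CO2H (1:1), THF, 0 °C → rt
Reagents that add atoms: none
Why: Fluoride-induced cleavage of a primary silyl ether; the acetic acid buffer keeps the alkoxide concentration low so that the ester is neither hydrolysed nor attacked by the new alcohol.

## Compound list

1 | orcinol (5-methylbenzene-1,3-diol) | Cc1cc(O)cc(O)c1 | starting material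
2 | 1,3-bis(methoxymethoxy)-5-methylbenzene | COCOc1cc(C)cc(OCOC)c1 | intermediate
3 | [2,6-bis(methoxymethoxy)-4-methylphenyl]lithium | [Li]c1c(OCOC)cc(C)cc1OCOC | intermediate (not isolated)
4 | 2-bromo-1,3-bis(methoxymethoxy)-5-methylbenzene | COCOc1cc(C)cc(OCOC)c1Br | intermediate
5 | 2-bromo-3-(methoxymethoxy)-5-methylphenol | COCOc1cc(C)cc(O)c1Br | intermediate
6 | chloroacetone | CC(=O)CCl | starting material
7 | 1-[2-bromo-3-(methoxymethoxy)-5-methylphenoxy]propan-2-one | CC(=O)COc1cc(C)cc(OCOC)c1Br | intermediate
8 | glycolaldehyde dimer (1,4-dioxane-2,5-diol) | OC1COC(O)CO1 | starting material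
9 | methyl (triphenylphosphoranylidene)acetate | COC(=O)C=P(c1ccccc1)(c1ccccc1)c1ccccc1 | starting material
10 | methyl (E)-4-hydroxybut-2-enoate | COC(=O)/C=C/CO | intermediate
11 | methyl (E)-4-(triisopropylsilyloxy)but-2-enoate | COC(=O)/C=C/CO[Si](C(C)C)(C(C)C)C(C)C | intermediate
12 | methyl 4-[2-bromo-3-(methoxymethoxy)-5-methylphenoxy]-5-oxo-3-[(triisopropylsilyloxy)methyl]hexanoate (racemic, mixture of diastereomers) | COC(=O)CC(CO[Si](C(C)C)(C(C)C)C(C)C)C(Oc1cc(C)cc(OCOC)c1Br)C(C)=O | intermediate (not isolated)
13 | 4-[2-bromo-3-(methoxymethoxy)-5-methylphenoxy]-5-[(triisopropylsilyloxy)methyl]cyclohexane-1,3-dione (racemic, mixture of diastereomers) | O=C1CC(=O)C(Oc2cc(C)cc(OCOC)c2Br)C(CO[Si](C(C)C)(C(C)C)C(C)C)C1 | intermediate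
14 | 6-[2-bromo-3-(methoxymethoxy)-5-methylphenoxy]-3-methoxy-5-[(triisopropylsilyloxy)methyl]cyclohex-2-en-1-one (racemic, mixture of diastereomers) | COC1=CC(=O)C(Oc2cc(C)cc(OCOC)c2Br)C(CO[Si](C(C)C)(C(C)C)C(C)C)C1 | intermediate
15 | lithium dienolate of 14 (racemic) | [Li]OC1=C(Oc2cc(C)cc(OCOC)c2Br)C(CO[Si](C(C)C)(C(C)C)C(C)C)CC(OC)=C1 | intermediate (not isolated)
16 | 6-[2-bromo-3-(methoxymethoxy)-5-methylphenoxy]-3-methoxy-6-(phenylselanyl)-5-[(triisopropylsilyloxy)methyl]cyclohex-2-en-1-one (racemic, selenium expected trans to the silyloxymethyl group) | COC1=CC(=O)C(Oc2cc(C)cc(OCOC)c2Br)([Se]c2ccccc2)C(CO[Si](C(C)C)(C(C)C)C(C)C)C1 | intermediate (not isolated)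
17 | selenoxide of 16 (mixture of stereoisomers) | COC1=CC(=O)C(Oc2cc(C)cc(OCOC)c2Br)([Se](=O)c2ccccc2)C(CO[Si](C(C)C)(C(C)C)C(C)C)C1 | intermediate (not isolated)
18 | 2-[2-bromo-3-(methoxymethoxy)-5-methylphenoxy]-5-methoxy-3-[(triisopropylsilyloxy)methyl]cyclohexa-2,5-dien-1-one | COC1=CC(=O)C(Oc2cc(C)cc(OCOC)c2Br)=C(CO[Si](C(C)C)(C(C)C)C(C)C)C1 | intermediate (not isolated)
19 | 2-[2-bromo-3-(methoxymethoxy)-5-methylphenoxy]-5-methoxy-3-[(triisopropylsilyloxy)methyl]phenol | COc1cc(O)c(Oc2cc(C)cc(OCOC)c2Br)c(CO[Si](C(C)C)(C(C)C)C(C)C)c1 | intermediate
20 | prenyl bromide (1-bromo-3-methylbut-2-ene) | CC(C)=CCBr | starting material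
21 | {[2-(2-bromo-3-(methoxymethoxy)-5-methylphenoxy)-5-methoxy-3-(3-methylbut-2-enyloxy)benzyl]oxy}triisopropylsilane | COc1cc(OCC=C(C)C)c(Oc2cc(C)cc(OCOC)c2Br)c(CO[Si](C(C)C)(C(C)C)C(C)C)c1 | intermediate
22 | aryllithium from 21 (lithium in place of bromine) | [Li]c1c(OCOC)cc(C)cc1Oc1c(CO[Si](C(C)C)(C(C)C)C(C)C)cc(OC)cc1OCC=C(C)C | intermediate (not isolated)
23 | methyl 2-(methoxymethoxy)-6-{4-methoxy-2-(3-methylbut-2-enyloxy)-6-[(triisopropylsilyloxy)methyl]phenoxy}-4-methylbenzoate | COC(=O)c1c(OCOC)cc(C)cc1Oc1c(CO[Si](C(C)C)(C(C)C)C(C)C)cc(OC)cc1OCC=C(C)C | intermediate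
24 | methyl 2-hydroxy-6-{4-methoxy-2-(3-methylbut-2-enyloxy)-6-[(triisopropylsilyloxy)methyl]phenoxy}-4-methylbenzoate | COC(=O)c1c(O)cc(C)cc1Oc1c(CO[Si](C(C)C)(C(C)C)C(C)C)cc(OC)cc1OCC=C(C)C | intermediate
25 | methyl 2-hydroxy-6-[2-(hydroxymethyl)-4-methoxy-6-(3-methylbut-2-enyloxy)phenoxy]-4-methylbenzoate | COC(=O)c1c(O)cc(C)cc1Oc1c(CO)cc(OC)cc1OCC=C(C)C | target

## Step count and least certain steps

Total step count: 13. Longest linear sequence: 11 steps (steps 1 to 4 and 7 to 13, from orcinol 1); the enoate branch (steps 5 and 6) joins at step 7.

**Step 7 (key step).**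
- What may go wrong: conjugate addition of a hindered, stabilised enolate to a beta-substituted enoate may be slow. Base-induced isomerisation of 11 by gamma-deprotonation, or aldol self-condensation of 7, could then take over. Addition through the methyl carbon would give the wrong dione.
- Fallback: the two bond formations are separated and the enolate is fixed beforehand. Ketone 7 is converted under equilibrating silylation ((CH3)3SiCl, NaI, Et3N, CH3CN) into the enol silane at the aryloxy carbon, (Z)-{[1-(2-bromo-3-(methoxymethoxy)-5-methylphenoxy)prop-1-en-2-yl]oxy}trimethylsilane F1. The enolate of F1 is released with CsF in the presence of 11, where it can only add through the oxygenated carbon. Adduct 12 is then isolated and closed in a separate Claisen (Dieckmann-type) step with KOC(CH3)3 in THF, which returns to the route at 13.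

**Step 8.**
- What may go wrong: competing addition of methanol at the C6 carbonyl would put the methyl group on the wrong oxygen. Some aryl acetal may also be lost during equilibration.
- Fallback: the oxygens are told apart after aromatisation, by size.
  - Dione 13 is doubly enolised (LiN(i-Pr)2, 2.2 equiv, (CH3)3SiCl) to the bis(enol silane) {[4-(2-bromo-3-(methoxymethoxy)-5-methylphenoxy)-5-((triisopropylsilyloxy)methyl)cyclohexa-1,3-diene-1,3-diyl]bis(oxy)}bis(trimethylsilane) F2. Its regioisomer would serve equally.
  - Saegusa–Ito oxidation with Pd(OAc)2 in CH3CN, then K2CO3 in CH3OH, gives 4-[2-bromo-3-(methoxymethoxy)-5-methylphenoxy]-5-[(triisopropylsilyloxy)methyl]benzene-1,3-diol F3.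
  - The hydroxyl remote from the aryloxy group is silylated with t-BuPh2SiCl and imidazole, giving 2-[2-bromo-3-(methoxymethoxy)-5-methylphenoxy]-5-(tert-butyldiphenylsilyloxy)-3-[(triisopropylsilyloxy)methyl]phenol F4.
  - The remaining phenol is alkylated with 20 (K2CO3, DMF), giving the prenyl ether of F4, named [3-(2-bromo-3-(methoxymethoxy)-5-methylphenoxy)-5-(3-methylbut-2-enyloxy)-4-((triisopropylsilyloxy)methyl)phenoxy](tert-butyl)diphenylsilane F5.
  - CsF and CH3I in DMF exchange the aryl silyl ether for the methyl ether, which returns to the route at 21.

**Step 9.**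
- What may go wrong: selenenylation at a fully substituted carbon may be sluggish. The electron-rich phenol may be oxidised or selenenylated by the selenium by-products as it forms.
- Fallback: the enolate 15 from 14 is trapped on oxygen with (CH3)3SiCl to give [2-(2-bromo-3-(methoxymethoxy)-5-methylphenoxy)-5-methoxy-3-((triisopropylsilyloxy)methyl)cyclohexa-1,5-dienyl]oxytrimethylsilane F6. This is dehydrogenated by Saegusa–Ito oxidation with Pd(OAc)2 in CH3CN. No electrophile has to bond to the hindered carbon, and the hindered aryl bromide should not react with the zerovalent palladium formed, since no phosphine is present at room temperature. Dienone 18 tautomerises as before, which returns to the route at 19.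

**Step 12.**
- What may go wrong: the acid needed for the acetal may ionise the prenyl ether, with loss or migration of the prenyl group.
- Fallback: the prenyl group is introduced only after all acid treatment.
  - Phenol 19 is protected with CH3OCH2Cl and i-Pr2NEt as 2-bromo-1-(methoxymethoxy)-3-{4-methoxy-2-(methoxymethoxy)-6-[(triisopropylsilyloxy)methyl]phenoxy}-5-methylbenzene F7.
  - Exchange and acylation as in step 11 give methyl 2-(methoxymethoxy)-6-{4-methoxy-2-(methoxymethoxy)-6-[(triisopropylsilyloxy)methyl]phenoxy}-4-methylbenzoate F8.
  - Methanolic HCl removes both acetals to give methyl 2-hydroxy-6-{2-hydroxy-4-methoxy-6-[(triisopropylsilyloxy)methyl]phenoxy}-4-methylbenzoate F9.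
  - K2CO3 and 20 in acetone alkylate only the ring B phenol, because the ring A hydroxyl is held in a hydrogen bond to the ester and is a poor nucleophile. This returns to the route at 24.

**Step 3.**
- What may go wrong: the second acetal may be cleaved before the first is consumed, so the yield per pass is limited.
- Fallback: the desymmetrisation is moved to the alkylation.
  - Bromide 4 is fully deprotected (HCl, CH3OH) to 2-bromo-5-methylbenzene-1,3-diol F10.
  - F10, used in excess and recovered by base extraction, is mono-alkylated with 6 (K2CO3, acetone) to 1-(2-bromo-3-hydroxy-5-methylphenoxy)propan-2-one F11.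
  - CH3OCH2Cl and i-Pr2NEt then return to the route at 7.

**Step 11.**
- What may go wrong: a second addition of 22 to the ester just formed, or proton transfer to 22 from a benzylic or allylic position before the quench.
- Fallback: aryllithium 22, made from 21 as before, is quenched with gaseous CO2 to a carboxylate that cannot add a second aryllithium. Work-up gives 2-(methoxymethoxy)-6-{4-methoxy-2-(3-methylbut-2-enyloxy)-6-[(triisopropylsilyloxy)methyl]phenoxy}-4-methylbenzoic acid F12, which is esterified with CH3I and K2CO3 in DMF. This returns to the route at 23.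

## Further compounds

F1 | step 7 | (Z)-{[1-(2-bromo-3-(methoxymethoxy)-5-methylphenoxy)prop-1-en-2-yl]oxy}trimethylsilane | C/C(O[Si](C)(C)C)=C/Oc1cc(C)cc(OCOC)c1Br
F2 | step 8 | {[4-(2-bromo-3-(methoxymethoxy)-5-methylphenoxy)-5-((triisopropylsilyloxy)methyl)cyclohexa-1,3-diene-1,3-diyl]bis(oxy)}bis(trimethylsilane) (racemic) | C[Si](C)(C)OC1=CC(O[Si](C)(C)C)=C(Oc2cc(C)cc(OCOC)c2Br)C(CO[Si](C(C)C)(C(C)C)C(C)C)C1
F3 | step 8 | 4-[2-bromo-3-(methoxymethoxy)-5-methylphenoxy]-5-[(triisopropylsilyloxy)methyl]benzene-1,3-diol | Oc1cc(O)c(Oc2cc(C)cc(OCOC)c2Br)c(CO[Si](C(C)C)(C(C)C)C(C)C)c1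
F4 | step 8 | 2-[2-bromo-3-(methoxymethoxy)-5-methylphenoxy]-5-(tert-butyldiphenylsilyloxy)-3-[(triisopropylsilyloxy)methyl]phenol | CC(C)(C)[Si](Oc1cc(O)c(Oc2cc(C)cc(OCOC)c2Br)c(CO[Si](C(C)C)(C(C)C)C(C)C)c1)(c1ccccc1)c1ccccc1
F5 | step 8 | [3-(2-bromo-3-(methoxymethoxy)-5-methylphenoxy)-5-(3-methylbut-2-enyloxy)-4-((triisopropylsilyloxy)methyl)phenoxy](tert-butyl)diphenylsilane | CC(C)(C)[Si](Oc1cc(OCC=C(C)C)c(Oc2cc(C)cc(OCOC)c2Br)c(CO[Si](C(C)C)(C(C)C)C(C)C)c1)(c1ccccc1)c1ccccc1
F6 | step 9 | [2-(2-bromo-3-(methoxymethoxy)-5-methylphenoxy)-5-methoxy-3-((triisopropylsilyloxy)methyl)cyclohexa-1,5-dienyl]oxytrimethylsilane (racemic) | COC1=CC(O[Si](C)(C)C)=C(Oc2cc(C)cc(OCOC)c2Br)C(CO[Si](C(C)C)(C(C)C)C(C)C)C1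
F7 | step 12 | 2-bromo-1-(methoxymethoxy)-3-{4-methoxy-2-(methoxymethoxy)-6-[(triisopropylsilyloxy)methyl]phenoxy}-5-methylbenzene | COCOc1cc(OC)cc(CO[Si](C(C)C)(C(C)C)C(C)C)c1Oc1cc(C)cc(OCOC)c1Br
F8 | step 12 | methyl 2-(methoxymethoxy)-6-{4-methoxy-2-(methoxymethoxy)-6-[(triisopropylsilyloxy)methyl]phenoxy}-4-methylbenzoate | COC(=O)c1c(OCOC)cc(C)cc1Oc1c(CO[Si](C(C)C)(C(C)C)C(C)C)cc(OC)cc1OCOC
F9 | step 12 | methyl 2-hydroxy-6-{2-hydroxy-4-methoxy-6-[(triisopropylsilyloxy)methyl]phenoxy}-4-methylbenzoate | COC(=O)c1c(O)cc(C)cc1Oc1c(CO[Si](C(C)C)(C(C)C)C(C)C)cc(OC)cc1O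
F10 | step 3 | 2-bromo-5-methylbenzene-1,3-diol | Cc1cc(O)c(Br)c(O)c1
F11 | step 3 | 1-(2-bromo-3-hydroxy-5-methylphenoxy)propan-2-one | CC(=O)COc1cc(C)cc(O)c1Br
F12 | step 11 | 2-(methoxymethoxy)-6-{4-methoxy-2-(3-methylbut-2-enyloxy)-6-[(triisopropylsilyloxy)methyl]phenoxy}-4-methylbenzoic acid | OC(=O)c1c(OCOC)cc(C)cc1Oc1c(CO[Si](C(C)C)(C(C)C)C(C)C)cc(OC)cc1OCC=C(C)C
A1 | alternative 1 | methyl 4-methyl-2-(triisopropylsilyloxy)-6-{4-methoxy-2-(3-methylbut-2-enyloxy)-6-[(triisopropylsilyloxy)methyl]phenoxy}benzoate | COC(=O)c1c(O[Si](C(C)C)(C(C)C)C(C)C)cc(C)cc1Oc1c(CO[Si](C(C)C)(C(C)C)C(C)C)cc(OC)cc1OCC=C(C)C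
A2 | alternative 1 | {[2-(ethynyloxy)-5-methoxy-3-(3-methylbut-2-enyloxy)benzyl]oxy}triisopropylsilane | C#COc1c(CO[Si](C(C)C)(C(C)C)C(C)C)cc(OC)cc1OCC=C(C)C
A3 | alternative 1 | methyl 6-methyl-2-oxo-4-(triisopropylsilyloxy)-2H-pyran-3-carboxylate | COC(=O)C1=C(O[Si](C(C)C)(C(C)C)C(C)C)C=C(C)OC1=O
A4 | alternative 1 | 4-methoxy-2-(3-methylbut-2-enyloxy)-6-[(triisopropylsilyloxy)methyl]phenol | COc1cc(CO[Si](C(C)C)(C(C)C)C(C)C)c(O)c(OCC=C(C)C)c1
A5 | alternative 2 | methyl 2-(tert-butyldimethylsilyloxy)-6-{2-[(tert-butyldimethylsilyloxy)methyl]-6-hydroxy-4-methoxyphenoxy}-4-methylbenzoate | COC(=O)c1c(O[Si](C)(C)C(C)(C)C)cc(C)cc1Oc1c(CO[Si](C)(C)C(C)(C)C)cc(OC)cc1O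
A6 | alternative 2 | methyl 2-(tert-butyldimethylsilyloxy)-6-{[(E)-2-((tert-butyldimethylsilyloxy)methyl)-4-diazo-3-oxobut-1-enyl]oxy}-4-methylbenzoate | COC(=O)c1c(O[Si](C)(C)C(C)(C)C)cc(C)cc1O/C=C(\CO[Si](C)(C)C(C)(C)C)C(=O)C=[N+]=[N-]
A7 | alternative 2 | methyl 2-(tert-butyldimethylsilyloxy)-6-{[(Z)-2-((tert-butyldimethylsilyloxy)methyl)-4-oxobuta-1,3-dienyl]oxy}-4-methylbenzoate | COC(=O)c1c(O[Si](C)(C)C(C)(C)C)cc(C)cc1O/C=C(\CO[Si](C)(C)C(C)(C)C)C=C=O
A8 | alternative 2 | methoxyacetylene | COC#C
A9 | alternative 3 | 2-(methoxymethoxy)-6-{4-methoxy-2-(3-methylbut-2-enyloxy)-6-[(triisopropylsilyloxy)methyl]phenoxy}-4-methylbenzoic acid | OC(=O)c1c(OCOC)cc(C)cc1Oc1c(CO[Si](C(C)C)(C(C)C)C(C)C)cc(OC)cc1OCC=C(C)C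
A10 | alternative 3 | 3-(methoxymethoxy)-5-methyl-2-(trimethylsilyl)phenyl trifluoromethanesulfonate | COCOc1cc(C)cc(OS(=O)(=O)C(F)(F)F)c1[Si](C)(C)C
A11 | alternative 3 | 3-(methoxymethoxy)-5-methylbenzyne | COCOC1=CC(C)=CC#C1
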